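The runs are calculated with made-up constants.

Reciprocal minutes are the unit for this flask: take the fraction of L left between two readings, take its logarithm and divide by the time between them. In both runs E is charged into a closed, stirred flask, L rises and then declines. The flask asked about is Friday's, at 15 min.

| flask | E | temperature | remark | time |
|---|---|---|---|---|
| Friday's | 20 mM | 90 °C | the very flask that is asked about, followed so far |  |
| Tuesday's | 20 mM | 75 °C | run made earlier |  |
| flask | 20 mM | 90 °C |  | 15 min |

| run | time / min | L / % | E / % |
|---|---|---|---|
| Friday's | 0.500 | 64 | 9 |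
| Friday's | 1.33 | 61 | 1 |
| Friday's | 2.50 | 52 | 2 |
| Friday's | 4.00 | 40 | 0 |
| Friday's | 5.00 | 38 | 1 |
| Friday's | 8.00 | 32 | 3 |
| Friday's | 10.0 | 25 | 0 |
| Tuesday's | 1.00 | 43 | 19 |
| Tuesday's | 3.00 | 55 | 4 |
| Tuesday's | 5.00 | 51 | 2 |
| Tuesday's | 8.00 | 45 | 0 |
| Tuesday's | 10.0 | 42 | 3 |
| Tuesday's | 15.0 | 32 | 2 |
| Tuesday's | 20.0 | 27 | 1 |

(each reading ± 2 percentage points)

- north-east: at 15 min take out 90% of the L then present, then wait 8.0 min
- west: at 15 min raise the temperature by 15 K, then wait 8.0 min
- north: at 15 min add E, 50.0% of the amount charged, then wait 8.0 min
- south-west: change nothing and wait 8.0 min more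

- L, in percent of the E first charged, at 15 min
- the option that brings most further L ("none" if no option brings more than 2 percentage points) (north-east / west / north / south-west / none)
- L present, with what was taken out counted in, in percent of the E first charged, after north-east
- L present, with what was taken out counted in, in percent of the E first charged, after west

- percentages count the E that a species holds: one D counts as two
- L that was removed still counts
- what may be going on: E <-> Z; E -> L; Z -> J; L <-> J; L <-> Q; E + L -> D
- additions bring no volume worth counting

Read the L column of Friday's run from the row where E reads 1%, at 1.33 min. There c(L) reads 61%, and at 10.0 min it reads 25%, which gives an apparent first-order rate of 0.103 min⁻¹.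

Tuesday's column, from the row where E reads 4%, goes from 55% at 3.00 min to 27% at 20.0 min, which gives 0.0419 min⁻¹. Set against each other, the two columns say that 15 K multiplies this rate by 2.46, as a reading with its scatter.

Carrying that factor one step further is my own extrapolation: 15 K above Friday's flask the rate reads 0.253 min⁻¹. Over 8.0 min this leaves 13.2% of the distance between c(L) and its resting level, the equilibrium mixture at the new temperature. I call this the gap left: the fraction of that distance not yet travelled after the wait. So my reckoning for west is that c(L) ends near the resting level of the hotter flask, a level these runs don't show.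

The forecast gives 21% at 15 min, 27.5% after north-east and 18% after west, and it picks north. Of heating it says: “The plateau seems little changed”.

The flask gives 23.6% at 15 min, 37.1% after north-east and 46.1% after west. The best option is west, with a gain of 23 percentage points.

    E ⇌ Z (K = 0.500, k = 0.228 s⁻¹, Ea = 86.0 kJ mol⁻¹, ΔH = −40.0 kJ mol⁻¹)
    E → L (k = 0.0717 s⁻¹, Ea = 94.0 kJ mol⁻¹)
    Z → J (k = 0.0414 s⁻¹, Ea = 90.0 kJ mol⁻¹)
    L ⇌ J (K = 0.363, k = 8.59 × 10⁻⁴ s⁻¹, Ea = 99.0 kJ mol⁻¹, ΔH = −79.0 kJ mol⁻¹)
    L ⇌ Q (K = 3.19, k = 0.00320 s⁻¹, Ea = 95.0 kJ mol⁻¹, ΔH = −90.0 kJ mol⁻¹)
    E + L → D (k = 0.176 M⁻¹ s⁻¹, Ea = 70.0 kJ mol⁻¹)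
    (constants at 90 °C)

A neighbour flask run at 105 °C from the start has a gap left of 2.25% at 15 min, so its 46.3% stands for the hotter resting level. With the gap left, west on Friday's flask should reach 43.3%, and it reaches 46.1%. In Friday's flask L stands at 23.6% at 15 min through the turning of L into Q, both ways: the same run without that step holds 71.5%. Under west, Q falling back to L and J falling back to L are each a part of the climb: beside the 23 points of the full scheme, the gain brought by west is −8.8 points in the run without Q's return and 1.1 points in the run without J's.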